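**Retrosynthetic overview** (azulene numbering: C3 isopropyl, C3a hydroxyl, C6 methyl, C8 ester, C8a methyl)
1. The ester is made last and the C8 carbinol comes from the 8-ketone by chelation-controlled reduction; ring B (the cycloheptene) is cut at its C6=C7 double bond by ring-closing metathesis.
2. The metathesis triene is a ring A cyclopentane with a vinyl carbinol on C8a and a 3-methylbut-3-enyl chain on C3a; both arms are put on one ketone anti to the C3 isopropyl group (acrolein aldol at C8a, then organocerium addition at C3a), with no protecting groups.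
3. Ring A, its methyl and isopropyl groups and the C3 stereocentre are carved out of (S)-limonene: C=C cleavage and aldol ring contraction of the cyclohexene, then Baeyer–Villiger excision of the formyl carbon, which leaves a regiodefined C3a/C8a enol ester (nine of the ten limonene carbons are kept).
4. Enabling feature: in ring B the trisubstituted C6=C7 olefin lies between the allylic C8 carbinol and the C5 methylene, and its two halves hang cis on the adjacent, fully substituted ring A carbons C8a and C3a, so ring A holds the two olefin arms together for metathesis.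
5. Ring order: ring A (step 2), then ring B (step 6).

Key step: step 6

Remark: the target is read as (3R,3aS,8S,8aR), a cis-fused hydroazulene in which the 3-isopropyl, 3a-hydroxyl, 8a-methyl and 8-acyloxy groups all lie on one face.

**Step 1**
Reactants: 1 (S)-(−)-limonene
Product: 2 (S)-p-menth-1-ene
Conditions: H2 (1 atm), RhCl(PPh3)3 (1 mol%), toluene/EtOH, rt
Reagents that add atoms: none
Why: Chemoselective homogeneous alkene hydrogenation, in which the 1,1-disubstituted isopropenyl olefin should be reduced much faster than the trisubstituted ring olefin; the stereocentre is not involved.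

**Step 2**
Reactants: 2 (S)-p-menth-1-ene
Product: 4 (5R)-2-methyl-5-(propan-2-yl)cyclopent-1-ene-1-carbaldehyde, via keto aldehyde 3 (not isolated)
Conditions: O3, CH2Cl2/MeOH, −78 °C; Me2S, −78 °C → rt; then piperidine, AcOH (cat.), toluene, 80 °C
Reagents that add atoms: ozone, O=[O+][O-]
Why: Ozonolysis of the ring olefin followed by amine-catalysed intramolecular aldol condensation (enamine of the aldehyde onto the methyl ketone, five-membered ring) contracts the ring; the stereocentre is beta to the aldehyde and cannot epimerise.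

**Step 3**
Reactants: 4 (5R)-2-methyl-5-(propan-2-yl)cyclopent-1-ene-1-carbaldehyde
Product: 5 (5R)-2-methyl-5-(propan-2-yl)cyclopent-1-en-1-yl formate
Conditions: mCPBA (1.05 equiv), NaHCO3, CH2Cl2, 0 °C
Reagents that add atoms: 3-chloroperoxybenzoic acid (mCPBA), OOC(=O)c1cccc(Cl)c1
Why: Baeyer–Villiger oxidation of an alpha,beta-unsaturated aldehyde, in which the alkenyl group migrates to give the enol formate, a masked regiodefined enolate of the 2-methyl-5-isopropylcyclopentanone; no stereocentre is touched.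

**Step 4**
Reactants: 5 (5R)-2-methyl-5-(propan-2-yl)cyclopent-1-en-1-yl formate; 6 acrolein
Product: 8 (2R,5R)-2-(1-hydroxyprop-2-en-1-yl)-2-methyl-5-(propan-2-yl)cyclopentan-1-one (both carbinol epimers), via lithium enolate 7 (not isolated)
Conditions: MeLi (2.1 equiv), THF, −78 → 0 °C (5 added to MeLi); then 6, −78 °C; aq. NH4Cl
Reagents that add atoms: none
Why: Enol ester cleavage by MeLi gives the tetrasubstituted lithium enolate without equilibration (C3 is never enolised), and its aldol addition to acrolein (1,2-mode at low temperature) should occur on the face anti to the isopropyl group, setting the quaternary C8a with methyl cis to isopropyl; the carbinol centre forms as an epimer mixture that steps 7 and 8 make convergent.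

**Step 5**
Reactants: 8 (2R,5R)-2-(1-hydroxyprop-2-en-1-yl)-2-methyl-5-(propan-2-yl)cyclopentan-1-one; 9 4-bromo-2-methylbut-1-ene
Product: 11 (1S,2R,5R)-2-(1-hydroxyprop-2-en-1-yl)-2-methyl-1-(3-methylbut-3-en-1-yl)-5-(propan-2-yl)cyclopentan-1-ol (both carbinol epimers), via Grignard reagent 10 (not isolated)
Conditions: 9, Mg, Et2O, rt; CeCl3 (anhydrous), THF, −78 °C; then 8, −78 → −20 °C; aq. NH4Cl
Reagents that add atoms: none
Why: Organocerium-mediated Grignard 1,2-addition to a hindered, enolisable ketone; the metal alkoxide of the side-chain hydroxyl chelates the carbonyl and holds that branch near the carbonyl plane, leaving the angular methyl pseudo-axial, so the nucleophile should enter anti to both the methyl and the isopropyl group and set C3a with hydroxyl cis to both and the new chain cis to the vinyl carbinol arm.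

**Step 6**
Reactants: 11 (1S,2R,5R)-2-(1-hydroxyprop-2-en-1-yl)-2-methyl-1-(3-methylbut-3-en-1-yl)-5-(propan-2-yl)cyclopentan-1-ol
Product: 12 (3R,3aS,8aR)-6,8a-dimethyl-3-(propan-2-yl)-1,2,3,4,5,8-hexahydroazulene-3a,8(8aH)-diol (both C8 epimers)
Conditions: second-generation Grubbs catalyst RuCl2(=CHPh)(PCy3)(H2IMes) (5 mol%), CH2Cl2 (0.005 M), 40 °C
Reagents that add atoms: none
Why: Olefin metathesis by the Chauvin mechanism: the ruthenium alkylidene should load onto the monosubstituted vinyl group of the C8 carbinol and add to the 1,1-disubstituted olefin of the C3a chain through a ruthenacyclobutane, whose cycloreversion releases the C6=C7 double bond and, after turnover, ethene. The closest known reaction type is ring-closing metathesis of a terminal vinyl carbinol with a 2-substituted 1-alkene to give a 1-methylcycloheptene. Ring B closes as a seven-membered ring with an endocyclic trisubstituted olefin onto the existing ring A, and no other olefin pairing is available. No new stereocentre is formed; the Z geometry is enforced by the ring and the cis ring fusion is inherited from steps 4 and 5, which placed both arms on the same face of ring A. The step needs cyclisation over oligomerisation and tolerance of two free hydroxyls, which high dilution, the adjacent fully substituted C8a and C3a that hold the arms gauche, and the inability of the 1,1-disubstituted olefin to homodimerise should secure.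

**Step 7**
Reactants: 12 (3R,3aS,8aR)-6,8a-dimethyl-3-(propan-2-yl)-1,2,3,4,5,8-hexahydroazulene-3a,8(8aH)-diol
Product: 13 (3R,3aS,8aS)-3a-hydroxy-6,8a-dimethyl-3-(propan-2-yl)-2,3,3a,4,5,8a-hexahydroazulen-8(1H)-one
Conditions: Dess–Martin periodinane, NaHCO3, CH2Cl2, 0 °C → rt
Reagents that add atoms: none
Why: Dess–Martin oxidation of the secondary allylic alcohol merges both C8 epimers into one enone, while the tertiary alcohol is inert and the buffered, non-basic medium should avoid retro-aldol cleavage.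

**Step 8**
Reactants: 13 (3R,3aS,8aS)-3a-hydroxy-6,8a-dimethyl-3-(propan-2-yl)-2,3,3a,4,5,8a-hexahydroazulen-8(1H)-one
Product: 15 (3R,3aS,8S,8aR)-6,8a-dimethyl-3-(propan-2-yl)-1,2,3,4,5,8-hexahydroazulene-3a,8(8aH)-diol, via boron chelate 14 (not isolated)
Conditions: Et2BOMe, THF/MeOH (4:1), −78 °C; NaBH4, −78 °C; AcOH; MeOH, evaporation
Reagents that add atoms: none
Why: Narasaka–Prasad reduction, in which the diethylboryl group ties the C3a oxygen and the C8 carbonyl oxygen together on one face so that external hydride should add 1,2 from the opposite face (also anti to the angular methyl), giving the syn-1,3-diol with C8 (S).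

**Step 9**
Reactants: 15 (3R,3aS,8S,8aR)-6,8a-dimethyl-3-(propan-2-yl)-1,2,3,4,5,8-hexahydroazulene-3a,8(8aH)-diol; 16 4-methoxybenzoyl chloride
Product: 17 (3R,3aS,8S,8aR)-3a-hydroxy-6,8a-dimethyl-3-(propan-2-yl)-1,2,3,3a,4,5,8,8a-octahydroazulen-8-yl 4-methoxybenzoate
Conditions: pyridine, DMAP (cat.), CH2Cl2, 0 °C → rt
Reagents that add atoms: none
Why: DMAP-catalysed acylation should esterify the secondary allylic alcohol only, because the tertiary ring-fusion alcohol is too hindered to react.

**Compound list**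
1 | (S)-(−)-limonene, (4S)-1-methyl-4-(prop-1-en-2-yl)cyclohex-1-ene | CC1=CC[C@H](CC1)C(C)=C | starting material
2 | (S)-p-menth-1-ene, (4S)-1-methyl-4-(propan-2-yl)cyclohex-1-ene | CC1=CC[C@H](CC1)C(C)C | intermediate
3 | (3S)-6-oxo-3-(propan-2-yl)heptanal | O=CC[C@H](CCC(C)=O)C(C)C | intermediate
4 | (5R)-2-methyl-5-(propan-2-yl)cyclopent-1-ene-1-carbaldehyde | O=CC1=C(C)CC[C@@H]1C(C)C | intermediate
5 | (5R)-2-methyl-5-(propan-2-yl)cyclopent-1-en-1-yl formate | O=COC1=C(C)CC[C@@H]1C(C)C | intermediate
6 | acrolein (prop-2-enal) | C=CC=O | starting material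
7 | lithium (5R)-2-methyl-5-(propan-2-yl)cyclopent-1-en-1-olate | [Li]OC1=C(C)CC[C@@H]1C(C)C | intermediate
8 | (2R,5R)-2-(1-hydroxyprop-2-en-1-yl)-2-methyl-5-(propan-2-yl)cyclopentan-1-one, both carbinol epimers | C=CC(O)[C@@]1(C)CC[C@H](C(C)C)C1=O | intermediate
9 | 4-bromo-2-methylbut-1-ene | C=C(C)CCBr | starting material
10 | (3-methylbut-3-en-1-yl)magnesium bromide | C=C(C)CC[Mg]Br | intermediate
11 | (1S,2R,5R)-2-(1-hydroxyprop-2-en-1-yl)-2-methyl-1-(3-methylbut-3-en-1-yl)-5-(propan-2-yl)cyclopentan-1-ol, both carbinol epimers | C=CC(O)[C@@]1(C)CC[C@H](C(C)C)[C@@]1(O)CCC(C)=C | intermediate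
12 | (3R,3aS,8aR)-6,8a-dimethyl-3-(propan-2-yl)-1,2,3,4,5,8-hexahydroazulene-3a,8(8aH)-diol, both C8 epimers | OC1C=C(C)CC[C@]2(O)[C@@H](C(C)C)CC[C@]12C | intermediate
13 | (3R,3aS,8aS)-3a-hydroxy-6,8a-dimethyl-3-(propan-2-yl)-2,3,3a,4,5,8a-hexahydroazulen-8(1H)-one | O=C1C=C(C)CC[C@]2(O)[C@@H](C(C)C)CC[C@]12C | intermediate
14 | 3a-O-diethylboryl derivative of 13 (boron chelated to the C8 carbonyl) | O=C1C=C(C)CC[C@]2(OB(CC)CC)[C@@H](C(C)C)CC[C@]12C | intermediate
15 | (3R,3aS,8S,8aR)-6,8a-dimethyl-3-(propan-2-yl)-1,2,3,4,5,8-hexahydroazulene-3a,8(8aH)-diol | O[C@H]1C=C(C)CC[C@]2(O)[C@@H](C(C)C)CC[C@]12C | intermediate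
16 | 4-methoxybenzoyl chloride | COc1ccc(cc1)C(Cl)=O | starting material
17 | (3R,3aS,8S,8aR)-3a-hydroxy-6,8a-dimethyl-3-(propan-2-yl)-1,2,3,3a,4,5,8,8a-octahydroazulen-8-yl 4-methoxybenzoate | COc1ccc(C(=O)O[C@H]2C=C(C)CC[C@]3(O)[C@@H](C(C)C)CC[C@]23C)cc1 | target

**Step count and risks**
Total step count: 9. Longest linear sequence: 9 steps, from (S)-limonene.

Steps most likely to fail:

- **Step 4.** The enolate may add to acrolein with poor facial selectivity at C8a, add in the conjugate sense, or the aldolate may revert on work-up. The fallback sets out from 4 and delivers the carbinol carbon intramolecularly.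
  - Reduction with NaBH4 and CeCl3·7H2O in MeOH gives the allylic alcohol [(5R)-2-methyl-5-(propan-2-yl)cyclopent-1-en-1-yl]methanol F1.
  - NaH and 3-bromo-1-(trimethylsilyl)prop-1-yne give the propargylic ether trimethyl(3-{[(5R)-2-methyl-5-(propan-2-yl)cyclopent-1-en-1-yl]methoxy}prop-1-yn-1-yl)silane F2.
  - n-BuLi in THF at −78 °C triggers a [2,3]-Wittig rearrangement that should place the carbinol carbon on the methyl-bearing olefin carbon anti to the isopropyl group, giving 1-[(1S,3R)-1-methyl-2-methylidene-3-(propan-2-yl)cyclopentyl]-3-(trimethylsilyl)prop-2-yn-1-ol F3.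
  - Ozonolysis of the exocyclic methylene (O3, −78 °C; Me2S; the alkyne is spared) gives (2R,5R)-2-[1-hydroxy-3-(trimethylsilyl)prop-2-yn-1-yl]-2-methyl-5-(propan-2-yl)cyclopentan-1-one F4.
  - Tetrabutylammonium fluoride buffered with AcOH gives (2R,5R)-2-(1-hydroxyprop-2-yn-1-yl)-2-methyl-5-(propan-2-yl)cyclopentan-1-one F5.
  - Semihydrogenation (H2, Pd/CaCO3 poisoned with Pb(OAc)2, quinoline) comes back to the route at 8.

- **Step 5.** The organometallic may attack the wrong face of the ketone, or enolise it, or the aldol may cleave. The fallback sets out from 8 and ties the nucleophile to the C8 oxygen so that it can only add cis.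
  - Bromoacetyl bromide and pyridine give 1-[(1R,3R)-1-methyl-2-oxo-3-(propan-2-yl)cyclopentyl]prop-2-en-1-yl bromoacetate F6.
  - SmI2 in THF at −78 °C (intramolecular Reformatsky reaction) should give the cis-fused lactone (4aS,5R,7aR)-1-ethenyl-4a-hydroxy-7a-methyl-5-(propan-2-yl)hexahydrocyclopenta[c]pyran-3(1H)-one F7.
  - LiAlH4 gives the triol (1S,2R,5R)-1-(2-hydroxyethyl)-2-(1-hydroxyprop-2-en-1-yl)-2-methyl-5-(propan-2-yl)cyclopentan-1-ol F8.
  - TsCl in pyridine at 0 °C gives the primary tosylate 2-[(1S,2R,5R)-1-hydroxy-2-(1-hydroxyprop-2-en-1-yl)-2-methyl-5-(propan-2-yl)cyclopentyl]ethyl 4-methylbenzenesulfonate F9.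
  - Isopropenylmagnesium bromide with catalytic CuI in THF displaces the tosylate and comes back to the route at 11.

- **Step 8.** The boron chelate may fail to form across the ring, so hydride delivery could lose its facial bias. The fallback sets out from 13 and replaces chelation by steric shielding.
  - Triethylsilyl triflate and 2,6-lutidine give (3R,3aS,8aS)-6,8a-dimethyl-3-(propan-2-yl)-3a-[(triethylsilyl)oxy]-2,3,3a,4,5,8a-hexahydroazulen-8(1H)-one F10.
  - Luche reduction (NaBH4, CeCl3·7H2O, MeOH, −78 °C), with hydride entering anti to the angular methyl and the silyl ether, gives (3R,3aS,8S,8aR)-6,8a-dimethyl-3-(propan-2-yl)-3a-[(triethylsilyl)oxy]-1,2,3,3a,4,5,8,8a-octahydroazulen-8-ol F11.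
  - Acylation with 16, pyridine and DMAP gives (3R,3aS,8S,8aR)-6,8a-dimethyl-3-(propan-2-yl)-3a-[(triethylsilyl)oxy]-1,2,3,3a,4,5,8,8a-octahydroazulen-8-yl 4-methoxybenzoate F12.
  - HF·pyridine in THF removes the silyl group and comes back to the route at 17.

**Further compounds**
F1 | step 4 | [(5R)-2-methyl-5-(propan-2-yl)cyclopent-1-en-1-yl]methanol | OCC1=C(C)CC[C@@H]1C(C)C
F2 | step 4 | trimethyl(3-{[(5R)-2-methyl-5-(propan-2-yl)cyclopent-1-en-1-yl]methoxy}prop-1-yn-1-yl)silane | C[Si](C)(C)C#CCOCC1=C(C)CC[C@@H]1C(C)C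
F3 | step 4 | 1-[(1S,3R)-1-methyl-2-methylidene-3-(propan-2-yl)cyclopentyl]-3-(trimethylsilyl)prop-2-yn-1-ol | C[Si](C)(C)C#CC(O)[C@@]1(C)CC[C@H](C(C)C)C1=C
F4 | step 4 | (2R,5R)-2-[1-hydroxy-3-(trimethylsilyl)prop-2-yn-1-yl]-2-methyl-5-(propan-2-yl)cyclopentan-1-one | C[Si](C)(C)C#CC(O)[C@@]1(C)CC[C@H](C(C)C)C1=O
F5 | step 4 | (2R,5R)-2-(1-hydroxyprop-2-yn-1-yl)-2-methyl-5-(propan-2-yl)cyclopentan-1-one | C#CC(O)[C@@]1(C)CC[C@H](C(C)C)C1=O
F6 | step 5 | 1-[(1R,3R)-1-methyl-2-oxo-3-(propan-2-yl)cyclopentyl]prop-2-en-1-yl bromoacetate | C=CC(OC(=O)CBr)[C@@]1(C)CC[C@H](C(C)C)C1=O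
F7 | step 5 | (4aS,5R,7aR)-1-ethenyl-4a-hydroxy-7a-methyl-5-(propan-2-yl)hexahydrocyclopenta[c]pyran-3(1H)-one | C=CC1OC(=O)C[C@]2(O)[C@@H](C(C)C)CC[C@]12C
F8 | step 5 | (1S,2R,5R)-1-(2-hydroxyethyl)-2-(1-hydroxyprop-2-en-1-yl)-2-methyl-5-(propan-2-yl)cyclopentan-1-ol | C=CC(O)[C@@]1(C)CC[C@H](C(C)C)[C@@]1(O)CCO
F9 | step 5 | 2-[(1S,2R,5R)-1-hydroxy-2-(1-hydroxyprop-2-en-1-yl)-2-methyl-5-(propan-2-yl)cyclopentyl]ethyl 4-methylbenzenesulfonate | C=CC(O)[C@@]1(C)CC[C@H](C(C)C)[C@@]1(O)CCOS(=O)(=O)c1ccc(C)cc1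
F10 | step 8 | (3R,3aS,8aS)-6,8a-dimethyl-3-(propan-2-yl)-3a-[(triethylsilyl)oxy]-2,3,3a,4,5,8a-hexahydroazulen-8(1H)-one | O=C1C=C(C)CC[C@]2(O[Si](CC)(CC)CC)[C@@H](C(C)C)CC[C@]12C
F11 | step 8 | (3R,3aS,8S,8aR)-6,8a-dimethyl-3-(propan-2-yl)-3a-[(triethylsilyl)oxy]-1,2,3,3a,4,5,8,8a-octahydroazulen-8-ol | O[C@H]1C=C(C)CC[C@]2(O[Si](CC)(CC)CC)[C@@H](C(C)C)CC[C@]12C
F12 | step 8 | (3R,3aS,8S,8aR)-6,8a-dimethyl-3-(propan-2-yl)-3a-[(triethylsilyl)oxy]-1,2,3,3a,4,5,8,8a-octahydroazulen-8-yl 4-methoxybenzoate | COc1ccc(cc1)C(=O)O[C@H]1C=C(C)CC[C@]2(O[Si](CC)(CC)CC)[C@@H](C(C)C)CC[C@]12C
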